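## Analysis of the target

Kazinol K (29) is a 1,3-diarylpropane in which a saturated three-carbon chain joins ring A, a resorcinol, to ring B, a catechol one oxygen of which is part of a fused 2,2-dimethyl-2H-pyran. Ring positions are written with a hyphen, A-1 (chain), A-2 (OH), A-3 (H), A-4 (OH), A-5 (2-methylbut-3-en-2-yl), A-6 (H) and B-1 (chain), B-2 (prenyl), B-3 (pyran CH=), B-4 (pyran O), B-5 (OH), B-6 (H), whereas labels without a hyphen such as A1 or A2 denote compounds of the alternatives. The molecule has no stereocentre and no stereogenic double bond, so the problem is one of regiochemistry and chemoselectivity only. Sensitive groups are the three phenols (ring B is an oxidisable catechol monoether), the chromene and prenyl alkenes, the terminal vinyl group, and the A-4 hydroxyl next to the A-5 dimethylallyl group, which cyclises to a dihydrobenzofuran under acid, so hydrogenation, strong acid and strong oxidants are excluded late in the route. The difficulty lies in ring B, which is pentasubstituted with B-1 to B-5 contiguous, two neighbouring oxygens that end differently and two neighbouring carbon substituents of different kinds, and in the quaternary carbon at A-5. The strategy rests on the fact that the oxygen pair B-4/B-5 lies across the ring from the carbon pair B-1/B-2, linked by B-3 and B-6, so that B-3–B-4–B-5–B-6 is a 2,3-dioxygenated butadiene and B-1–B-2 a disubstituted alkyne. An ester at B-1 activates that alkyne, later makes the B-4 hydroxyl (para) more acidic than the B-5 hydroxyl, and finally supplies the first chain carbon.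

## Retrosynthetic reasoning

**Unmasking.** 29 is traced to its tris(triisopropylsilyl) ether 28. Silicon is chosen because the ethers come off under neutral, non-reductive conditions, whereas acid would endanger the A-4 hydroxyl/A-5 dimethylallyl pair and hydrogenolysis the alkenes.

**Chain–ring A bond.** 28 is cut at the A-1–CH2 bond into allyl chromene 20 and aryl bromide 26. This is the one chain bond that an sp2–sp3 cross-coupling can make without leaving an alkene or carbonyl in the chain to be reduced afterwards. The forward step must hydroborate only the monosubstituted alkene of 20 and must leave no boron–hydrogen bond to reach the vinyl group of 26.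

**Allyl group.** 20 is cut between the benzylic carbon and the vinyl unit, leading back through chloride 18 and alcohol 16 to ester 15, with the vinyl unit coming from stannane 19. The ester carbon, needed upstream for other reasons, thereby becomes the first chain carbon. The forward coupling must give the benzylic carbon no cationic lifetime, because the B-2 prenyl alkene sits next to it.

**Pyran ring.** 15 is opened at the B-3–CH and O–CMe2 bonds to aryl propargyl ether 11, and further to phenol 10, then catechol 8 and chloride 9. A propargyl ether on the B-4 oxygen can only rearrange to B-3, since B-5 carries oxygen. The forward task is to place the ether on B-4 and not B-5; the para ester at B-1, helped by the para alkyl group at B-2 that weakens the B-5 hydroxyl, provides this.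

**Ring B.** 8 is taken back by two hydrogens to cyclohexa-1,4-diene 6, which is cut at B-2–B-3 and B-1–B-6 into diene 2 and ynoate 5. All five contiguous positions of ring B are then fixed by constitution, and no directing-group chemistry on a crowded arene is needed. The forward reaction must engage the alkyne and not the prenyl alkene.

**Cycloaddition partners.** 2 comes from diketone 1 by double enol silylation. 5 comes from 3 and 4 by forming the bond between the alkyne terminus and the primary allylic carbon.

**Ring A.** 26 is traced through phenol 25 and silyl ether 23 to prenyl ether 22, made from 21 and 4. The A-5–C(quaternary) bond is cut because a [3,3] shift of a prenyl ether on the A-4 oxygen delivers exactly the 1,1-dimethylallyl group, and the bromine of 21 already marks A-1.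

## Alternatives that were turned down

Alternative 1: The A-5 side chain is disconnected into its methyl and vinyl carbons on the fully assembled skeleton. The precursor A2 carries an acetyl group at A-5 and a tert-butyl carbonate on the A-4 oxygen. In the key step methyllithium A3 adds to the ketone, the new alkoxide takes over the carbonate and expels it to give the ortho-quinone methide A4, and vinylmagnesium bromide A5 adds in the conjugate sense to give the bis(methoxymethyl) ether A1.
- For: the quaternary carbon is made at low temperature with positional control dictated by the acetyl group, and ring A can be bought with the acetyl group already in place. On this point it is stronger than the thermal Claisen used here.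
- Against: it does nothing for ring B, the harder ring. The cascade runs on the most advanced intermediate. A4 can lose its quinone methide character by a 1,5-hydrogen shift from one of its methyl groups, or take up a second methyl nucleophile. The methoxymethyl groups of A1 must finally be removed with acid next to the acid-labile A-4/A-5 pair and the chromene.
- Comparison: the chosen route concedes the elegance at A-5 but makes that carbon on a small early fragment where failure is cheap, spends its key step on ring B, and ends with a neutral desilylation instead of acid.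

Alternative 2: The pyran O–B-4 bond and the B-5–O bond are disconnected together. The precursor A7 is a fluoroarene with fluorine at B-4 and a cis-alkenyl tertiary alcohol at B-3. An excess of a secondary alkyllithium deprotonates the alcohol and B-5, fluoride is lost to give the aryne A8, the tethered alkoxide adds at B-4 to close the pyran, and the B-5 aryl anion is borylated and oxidised to give the 8-hydroxychromene A6.
- For: both oxygens are placed in one flask, each by a different mechanism, so no catechol has to be differentiated and no dehydrogenation or high temperature is needed. On these points it is as strong or stronger.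
- Against: A7 is itself a 1,2,3,4-tetrasubstituted arene, so the contiguous-substituent problem is only moved upstream. The excess strong base meets the doubly activated B-2 methylene (benzylic and allylic) and the benzylic CH2O group. The alkene must be cis or the ring cannot close. The aryne can also be attacked by the alkyllithium.
- Comparison: the chosen route builds the ring under neutral thermal conditions with the prenyl group never exposed to organolithiums, and pays for this with one regioselective O-alkylation that the ester controls.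

Alternative 3: The B-2–CH2 and B-3–CH2 bonds are disconnected together. A gallate-derived silyl triflate A10 gives the B-2/B-3 aryne with fluoride, and a zerovalent palladium catalyst with a prenyl halide and a prenylstannane adds two prenyl groups across it to give A9.
- For: a cheap aromatic starting material already carries the oxygens, and two bonds are formed at the most crowded positions in one operation. On starting-material cost and on avoiding a dehydrogenation it is stronger.
- Against: B-3 receives a prenyl group where the target needs the chromene carbon. That prenyl must later be cyclised oxidatively onto the B-4 oxygen while the identical group at B-2 survives, and the acetonide must be opened with B-4/B-5 differentiation on a catechol that oxidants convert to a quinone. Each prenyl can couple through its primary or tertiary end. A10 itself needs several steps.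
- Comparison: the chosen route fixes the prenyl constitution in the alkyne before the ring exists and forms the chromene by a rearrangement that can only reach B-3, so it is shorter after the key step and has fewer selectivity questions.

Key step: step 3

Assumption on the chemistry: mono-alkylation of 21 is taken to occur at the hydroxyl para to bromine (the less hindered one, not hydrogen-bonded to bromine); no compound of the route carries a stereocentre apart from the transient dienones 12 and 24, which are racemic.

## Route

Step 1
Reactants: 1 butane-2,3-dione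
Product: 2 2,3-bis(trimethylsilyloxy)buta-1,3-diene
Conditions: TMSOTf (2.2 equiv), Et3N (2.5 equiv), Et2O, 0 °C to rt; distillation
Reagents that add atoms: trimethylsilyl trifluoromethanesulfonate, C[Si](C)(C)OS(=O)(=O)C(F)(F)F
Why: Amine/silyl triflate enol silylation of both ketones; the methyl groups hold the only α-hydrogens, so only the 2,3-bis(silyloxy)diene can form.

Step 2
Reactants: 3 methyl propiolate; 4 1-bromo-3-methylbut-2-ene (prenyl bromide)
Product: 5 methyl 6-methylhept-5-en-2-ynoate
Conditions: CuI (10 mol%), K2CO3 (1.5 equiv), Bu4NI (10 mol%), DMF, rt, argon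
Reagents that add atoms: none
Why: Monovalent-copper-catalysed allylation of a terminal alkyne: the copper acetylide of the acidic propiolate should attack the primary carbon of the allylic bromide, and the mild heterogeneous base limits isomerisation of the skipped enyne.

Step 3
Reactants: 2 2,3-bis(trimethylsilyloxy)buta-1,3-diene; 5 methyl 6-methylhept-5-en-2-ynoate
Product: 6 methyl 2-(3-methylbut-2-en-1-yl)-4,5-bis(trimethylsilyloxy)cyclohexa-1,4-diene-1-carboxylate
Conditions: 2 (2.5 equiv), PhMe, 2,6-di-tert-butyl-4-methylphenol (cat.), sealed tube, 140 °C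
Reagents that add atoms: none
Why: Thermal Diels–Alder reaction: a concerted suprafacial [4+2] cycloaddition between the HOMO of diene 2, raised by the two silyloxy donors, and the LUMO of ynoate 5, lowered by the ester. The closest known reaction type is the cycloaddition of 2,3-bis(silyloxy)butadienes with acetylenic esters to give 4,5-bis(silyloxy)cyclohexa-1,4-dienes as catechol precursors. The six-membered carbocycle, the future ring B, closes by intermolecular [4+2] annulation: the B-2–B-3 and B-1–B-6 bonds form in the same event, one π bond of the alkyne remains as the B-1=B-2 alkene and the diene contracts to the B-4=B-5 enediol bis-silyl ether. No stereocentre is created. Regiochemistry does not arise because 2 is symmetric about its central bond, so both orientations give the same adduct. The selectivity needed is chemoselectivity for the alkyne over the prenyl alkene, secured by the ester conjugation of the triple bond and by the electron-rich, trisubstituted and therefore mismatched character of the alkene. Acid-free thermal conditions with excess 2 are chosen because the β-alkyl group makes 5 only a moderate dienophile and the silyl enol ethers would not survive Lewis acids; 6 should be carried on crude.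

Step 4
Reactants: 6 methyl 2-(3-methylbut-2-en-1-yl)-4,5-bis(trimethylsilyloxy)cyclohexa-1,4-diene-1-carboxylate
Product: 8 methyl 4,5-dihydroxy-2-(3-methylbut-2-en-1-yl)benzoate, via aryl bis(trimethylsilyl) ether 7 (not isolated)
Conditions: DDQ (1.0 equiv), PhMe, 0 °C to rt; filter; then MeOH, citric acid (cat.), rt
Reagents that add atoms: none
Why: Quinone dehydrogenation of a cyclohexa-1,4-diene by hydride abstraction from a doubly allylic CH2 (the cation is stabilised by the adjacent silyloxy group) and proton loss; the silyl ethers shield the catechol from over-oxidation until methanolysis removes them.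

Step 5
Reactants: 8 methyl 4,5-dihydroxy-2-(3-methylbut-2-en-1-yl)benzoate; 9 3-chloro-3-methylbut-1-yne
Product: 10 methyl 5-hydroxy-4-[(2-methylbut-3-yn-2-yl)oxy]-2-(3-methylbut-2-en-1-yl)benzoate
Conditions: 9 (1.5 equiv), K2CO3 (1.1 equiv), KI (10 mol%), CuI (5 mol%), acetone, 45 °C, argon
Reagents that add atoms: none
Why: Copper-catalysed O-propargylation of a phenoxide with a tertiary propargylic chloride; one equivalent of carbonate should ionise the B-4 hydroxyl selectively because it is para to the ester, while the B-5 hydroxyl is para to an alkyl group and less acidic.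

Step 6
Reactants: 10 methyl 5-hydroxy-4-[(2-methylbut-3-yn-2-yl)oxy]-2-(3-methylbut-2-en-1-yl)benzoate
Product: 11 methyl 4-[(2-methylbut-3-yn-2-yl)oxy]-2-(3-methylbut-2-en-1-yl)-5-[(triisopropylsilyl)oxy]benzoate
Conditions: TIPSCl (1.3 equiv), imidazole (2.5 equiv), DMF, rt to 40 °C
Reagents that add atoms: chlorotriisopropylsilane, CC(C)[Si](Cl)(C(C)C)C(C)C
Why: Imidazole-promoted phenol silylation; capping the B-5 hydroxyl before heating removes addition of that phenol to the alkyne and gives a group that survives the basic coupling later.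

Step 7
Reactants: 11 methyl 4-[(2-methylbut-3-yn-2-yl)oxy]-2-(3-methylbut-2-en-1-yl)-5-[(triisopropylsilyl)oxy]benzoate
Product: 15 methyl 2,2-dimethyl-5-(3-methylbut-2-en-1-yl)-8-[(triisopropylsilyl)oxy]-2H-chromene-6-carboxylate, via allenyl cyclohexadienone 12 (not isolated), via ortho-allenylphenol 13 (not isolated), via ortho-quinone methide 14 (not isolated)
Conditions: PhNEt2, 185 °C
Reagents that add atoms: none
Why: Aryl propargyl ether Claisen rearrangement to B-3, the only ortho carbon bearing hydrogen, followed by enolisation, 1,5-hydrogen shift and oxa-6π electrocyclisation to the 2,2-dimethylchromene.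

Step 8
Reactants: 15 methyl 2,2-dimethyl-5-(3-methylbut-2-en-1-yl)-8-[(triisopropylsilyl)oxy]-2H-chromene-6-carboxylate
Product: 16 {2,2-dimethyl-5-(3-methylbut-2-en-1-yl)-8-[(triisopropylsilyl)oxy]-2H-chromen-6-yl}methanol
Conditions: i-Bu2AlH (2.5 equiv), CH2Cl2, −78 to 0 °C; aq. potassium sodium tartrate
Reagents that add atoms: none
Why: Aluminium hydride reduction of an aryl ester to the benzylic alcohol; alkenes and the aryl silyl ether are inert to the reagent.

Step 9
Reactants: 16 {2,2-dimethyl-5-(3-methylbut-2-en-1-yl)-8-[(triisopropylsilyl)oxy]-2H-chromen-6-yl}methanol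
Product: 18 6-(chloromethyl)-2,2-dimethyl-5-(3-methylbut-2-en-1-yl)-8-[(triisopropylsilyl)oxy]-2H-chromene, via benzylic mesylate 17 (not isolated)
Conditions: MsCl (1.3 equiv), Et3N (1.5 equiv), CH2Cl2, 0 °C to rt; used without chromatography
Reagents that add atoms: methanesulfonyl chloride, CS(=O)(=O)Cl (supplies the chlorine)
Why: Mesylation followed by in situ displacement by chloride, which is fast for a para-alkoxybenzylic mesylate; the non-ionising solvent and the chloride present keep the benzylic carbon from reacting with the neighbouring prenyl alkene.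

Step 10
Reactants: 18 6-(chloromethyl)-2,2-dimethyl-5-(3-methylbut-2-en-1-yl)-8-[(triisopropylsilyl)oxy]-2H-chromene; 19 tributyl(vinyl)stannane
Product: 20 {[2,2-dimethyl-5-(3-methylbut-2-en-1-yl)-6-(prop-2-en-1-yl)-2H-chromen-8-yl]oxy}tri(propan-2-yl)silane
Conditions: 19 (1.2 equiv), Pd(PPh3)4 (5 mol%), THF, 65 °C
Reagents that add atoms: none
Why: Stille coupling of a benzylic chloride with a vinylstannane under neutral conditions; oxidative addition to zerovalent palladium gives a benzyl complex without β-hydrogen, and transmetalation should outpace insertion into the trisubstituted prenyl alkene.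

Step 11
Reactants: 21 4-bromobenzene-1,3-diol; 4 1-bromo-3-methylbut-2-ene (prenyl bromide)
Product: 22 2-bromo-5-[(3-methylbut-2-en-1-yl)oxy]phenol
Conditions: 4 (1.0 equiv), K2CO3 (1.1 equiv), acetone, rt
Reagents that add atoms: none
Why: Williamson ether synthesis; the hydroxyl para to bromine is unhindered and not hydrogen-bonded to the halogen and should be alkylated in preference, with limiting bromide suppressing the bis-ether.

Step 12
Reactants: 22 2-bromo-5-[(3-methylbut-2-en-1-yl)oxy]phenol
Product: 23 {2-bromo-5-[(3-methylbut-2-en-1-yl)oxy]phenoxy}tri(propan-2-yl)silane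
Conditions: TIPSCl (1.3 equiv), imidazole (2.5 equiv), DMF, rt
Reagents that add atoms: chlorotriisopropylsilane, CC(C)[Si](Cl)(C(C)C)C(C)C
Why: Standard phenol silylation; the bulky silyl ether also shields the ring carbon between the two oxygens in the next step.

Step 13
Reactants: 23 {2-bromo-5-[(3-methylbut-2-en-1-yl)oxy]phenoxy}tri(propan-2-yl)silane
Product: 25 4-bromo-2-(2-methylbut-3-en-2-yl)-5-[(triisopropylsilyl)oxy]phenol, via cyclohexadienone 24 (not isolated)
Conditions: PhNEt2, 190 °C
Reagents that add atoms: none
Why: Aromatic Claisen rearrangement of an aryl prenyl ether; the [3,3] shift inverts the allyl unit and bonds its tertiary carbon to the ortho carbon para to the silyloxy group (A-5), the other ortho carbon being flanked by two oxygens and shielded by the triisopropylsilyl group, and the amine solvent suppresses acid-catalysed ring closure of the product.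

Step 14
Reactants: 25 4-bromo-2-(2-methylbut-3-en-2-yl)-5-[(triisopropylsilyl)oxy]phenol
Product: 26 1-bromo-5-(2-methylbut-3-en-2-yl)-2,4-bis[(triisopropylsilyl)oxy]benzene
Conditions: TIPSOTf (1.3 equiv), 2,6-lutidine (2.0 equiv), CH2Cl2, 0 °C to rt
Reagents that add atoms: triisopropylsilyl trifluoromethanesulfonate, CC(C)[Si](OS(=O)(=O)C(F)(F)F)(C(C)C)C(C)C
Why: Silyl triflate silylation copes with the phenol flanked by the quaternary carbon; excess hindered base keeps the medium free of acid.

Step 15
Reactants: 20 {[2,2-dimethyl-5-(3-methylbut-2-en-1-yl)-6-(prop-2-en-1-yl)-2H-chromen-8-yl]oxy}tri(propan-2-yl)silane; 26 1-bromo-5-(2-methylbut-3-en-2-yl)-2,4-bis[(triisopropylsilyl)oxy]benzene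
Product: 28 tris(triisopropylsilyl) ether of Kazinol K, via B-alkyl-9-borabicyclononane 27 (not isolated)
Conditions: 9-BBN-H (1.05 equiv), THF, 0 °C to rt; then aq. K3PO4 (3 M), 26 (0.95 equiv), Pd(OAc)2 (5 mol%), SPhos (10 mol%), THF, 60 °C
Reagents that add atoms: none
Why: Anti-Markovnikov hydroboration with a hindered dialkylborane is selective for the monosubstituted alkene over the prenyl and chromene alkenes, and the B-alkyl Suzuki–Miyaura coupling then forms the A-1–CH2 bond; aqueous base is added before 26 so that no B–H remains to attack its vinyl group.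

Step 16
Reactants: 28 tris(triisopropylsilyl) ether of Kazinol K
Product: 29 Kazinol K
Conditions: Bu4NF (3.6 equiv), AcOH (3.6 equiv), THF, 0 °C to rt, argon
Reagents that add atoms: none
Why: Fluoride cleavage of aryl silyl ethers driven by the Si–F bond; acetic acid buffering avoids free phenoxides of the catechol ring, and no acid or oxidant touches the alkenes.

## Compound list

1 | butane-2,3-dione | CC(=O)C(C)=O | starting material
2 | 2,3-bis(trimethylsilyloxy)buta-1,3-diene | C=C(O[Si](C)(C)C)C(=C)O[Si](C)(C)C | intermediate
3 | methyl propiolate | C#CC(=O)OC | starting material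
4 | 1-bromo-3-methylbut-2-ene (prenyl bromide) | CC(C)=CCBr | starting material
5 | methyl 6-methylhept-5-en-2-ynoate | COC(=O)C#CCC=C(C)C | intermediate
6 | methyl 2-(3-methylbut-2-en-1-yl)-4,5-bis(trimethylsilyloxy)cyclohexa-1,4-diene-1-carboxylate | COC(=O)C1=C(CC=C(C)C)CC(O[Si](C)(C)C)=C(O[Si](C)(C)C)C1 | intermediate
7 | methyl 2-(3-methylbut-2-en-1-yl)-4,5-bis(trimethylsilyloxy)benzoate | COC(=O)c1cc(O[Si](C)(C)C)c(O[Si](C)(C)C)cc1CC=C(C)C | intermediate (not isolated)
8 | methyl 4,5-dihydroxy-2-(3-methylbut-2-en-1-yl)benzoate | COC(=O)c1cc(O)c(O)cc1CC=C(C)C | intermediate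
9 | 3-chloro-3-methylbut-1-yne | C#CC(C)(C)Cl | starting material
10 | methyl 5-hydroxy-4-[(2-methylbut-3-yn-2-yl)oxy]-2-(3-methylbut-2-en-1-yl)benzoate | COC(=O)c1cc(O)c(OC(C)(C)C#C)cc1CC=C(C)C | intermediate
11 | methyl 4-[(2-methylbut-3-yn-2-yl)oxy]-2-(3-methylbut-2-en-1-yl)-5-[(triisopropylsilyl)oxy]benzoate | COC(=O)c1cc(O[Si](C(C)C)(C(C)C)C(C)C)c(OC(C)(C)C#C)cc1CC=C(C)C | intermediate
12 | methyl 3-(3-methylbuta-1,2-dien-1-yl)-2-(3-methylbut-2-en-1-yl)-4-oxo-5-[(triisopropylsilyl)oxy]cyclohexa-1,5-diene-1-carboxylate (racemic) | COC(=O)C1=C(CC=C(C)C)C(C=C=C(C)C)C(=O)C(O[Si](C(C)C)(C(C)C)C(C)C)=C1 | intermediate (not isolated)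
13 | methyl 4-hydroxy-3-(3-methylbuta-1,2-dien-1-yl)-2-(3-methylbut-2-en-1-yl)-5-[(triisopropylsilyl)oxy]benzoate | COC(=O)c1cc(O[Si](C(C)C)(C(C)C)C(C)C)c(O)c(C=C=C(C)C)c1CC=C(C)C | intermediate (not isolated)
14 | methyl 3-(3-methylbut-2-en-1-ylidene)-2-(3-methylbut-2-en-1-yl)-4-oxo-5-[(triisopropylsilyl)oxy]cyclohexa-1,5-diene-1-carboxylate | COC(=O)C1=C(CC=C(C)C)C(=CC=C(C)C)C(=O)C(O[Si](C(C)C)(C(C)C)C(C)C)=C1 | intermediate (not isolated)
15 | methyl 2,2-dimethyl-5-(3-methylbut-2-en-1-yl)-8-[(triisopropylsilyl)oxy]-2H-chromene-6-carboxylate | COC(=O)c1cc(O[Si](C(C)C)(C(C)C)C(C)C)c2OC(C)(C)C=Cc2c1CC=C(C)C | intermediate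
16 | {2,2-dimethyl-5-(3-methylbut-2-en-1-yl)-8-[(triisopropylsilyl)oxy]-2H-chromen-6-yl}methanol | OCc1cc(O[Si](C(C)C)(C(C)C)C(C)C)c2OC(C)(C)C=Cc2c1CC=C(C)C | intermediate
17 | {2,2-dimethyl-5-(3-methylbut-2-en-1-yl)-8-[(triisopropylsilyl)oxy]-2H-chromen-6-yl}methyl methanesulfonate | CS(=O)(=O)OCc1cc(O[Si](C(C)C)(C(C)C)C(C)C)c2OC(C)(C)C=Cc2c1CC=C(C)C | intermediate (not isolated)
18 | 6-(chloromethyl)-2,2-dimethyl-5-(3-methylbut-2-en-1-yl)-8-[(triisopropylsilyl)oxy]-2H-chromene | ClCc1cc(O[Si](C(C)C)(C(C)C)C(C)C)c2OC(C)(C)C=Cc2c1CC=C(C)C | intermediate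
19 | tributyl(vinyl)stannane | C=C[Sn](CCCC)(CCCC)CCCC | starting material
20 | {[2,2-dimethyl-5-(3-methylbut-2-en-1-yl)-6-(prop-2-en-1-yl)-2H-chromen-8-yl]oxy}tri(propan-2-yl)silane | C=CCc1cc(O[Si](C(C)C)(C(C)C)C(C)C)c2OC(C)(C)C=Cc2c1CC=C(C)C | intermediate
21 | 4-bromobenzene-1,3-diol | Oc1ccc(Br)c(O)c1 | starting material
22 | 2-bromo-5-[(3-methylbut-2-en-1-yl)oxy]phenol | CC(C)=CCOc1ccc(Br)c(O)c1 | intermediate
23 | {2-bromo-5-[(3-methylbut-2-en-1-yl)oxy]phenoxy}tri(propan-2-yl)silane | CC(C)=CCOc1ccc(Br)c(O[Si](C(C)C)(C(C)C)C(C)C)c1 | intermediate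
24 | 4-bromo-6-(2-methylbut-3-en-2-yl)-3-[(triisopropylsilyl)oxy]cyclohexa-2,4-dien-1-one (racemic) | O=C1C=C(O[Si](C(C)C)(C(C)C)C(C)C)C(Br)=CC1C(C)(C)C=C | intermediate (not isolated)
25 | 4-bromo-2-(2-methylbut-3-en-2-yl)-5-[(triisopropylsilyl)oxy]phenol | C=CC(C)(C)c1cc(Br)c(O[Si](C(C)C)(C(C)C)C(C)C)cc1O | intermediate
26 | 1-bromo-5-(2-methylbut-3-en-2-yl)-2,4-bis[(triisopropylsilyl)oxy]benzene | C=CC(C)(C)c1cc(Br)c(O[Si](C(C)C)(C(C)C)C(C)C)cc1O[Si](C(C)C)(C(C)C)C(C)C | intermediate
27 | 9-{3-[2,2-dimethyl-5-(3-methylbut-2-en-1-yl)-8-[(triisopropylsilyl)oxy]-2H-chromen-6-yl]propyl}-9-borabicyclo[3.3.1]nonane | CC(C)=CCc1c(CCCB3C4CCCC3CCC4)cc(O[Si](C(C)C)(C(C)C)C(C)C)c2OC(C)(C)C=Cc12 | intermediate (not isolated)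
28 | tris(triisopropylsilyl) ether of Kazinol K | C=CC(C)(C)c1cc(CCCc2cc(O[Si](C(C)C)(C(C)C)C(C)C)c3OC(C)(C)C=Cc3c2CC=C(C)C)c(O[Si](C(C)C)(C(C)C)C(C)C)cc1O[Si](C(C)C)(C(C)C)C(C)C | intermediate
29 | Kazinol K, 4-{3-[8-hydroxy-2,2-dimethyl-5-(3-methylbut-2-en-1-yl)-2H-chromen-6-yl]propyl}-6-(2-methylbut-3-en-2-yl)benzene-1,3-diol | C=CC(C)(C)c1cc(CCCc2cc(O)c3c(c2CC=C(C)C)C=CC(C)(C)O3)c(O)cc1O | target

## Summary and least certain steps

Total step count: 16. Longest linear sequence: 11 steps (step 1 or 2, then 3 to 10, 15 and 16); the ring A branch is 4 steps (11 to 14).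

**Step 3 (key step).** The β-alkyl ynoate 5 is only a moderate dienophile, so cycloaddition may be outrun by thermal desilylation and oligomerisation of 2 or by ene-type reaction at the prenyl alkene. The fallback sets out from 3 and 2 and returns at 8, keeping the same two ring-forming bonds but moving the prenyl group after the ring. 3 would be brominated at the alkyne terminus (NBS, AgNO3 cat., acetone) to methyl 3-bromoprop-2-ynoate F1, a more electron-poor and less hindered dienophile. Cycloaddition with 2 near 80 °C would give methyl 2-bromo-4,5-bis(trimethylsilyloxy)cyclohexa-1,4-diene-1-carboxylate F2. DDQ would convert it to methyl 2-bromo-4,5-bis(trimethylsilyloxy)benzoate F3, and methanolysis to methyl 2-bromo-4,5-dihydroxybenzoate F4. A Stille coupling of F4 with tributyl(3-methylbut-2-en-1-yl)stannane (Pd(PPh3)4, DMF, 90 °C) would place the prenyl group at B-2 and give 8.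

**Step 13 (with step 11).** Prolonged heating may cause abnormal Claisen rearrangement, ring closure of the freed phenol onto the new vinyl group or loss of the prenyl group; in step 11, alkylation may occur at the other hydroxyl. The fallback sets out from 21 and returns at 26 without any prenyl ether. 21 would be bis-silylated to 1-bromo-2,4-bis[(triisopropylsilyl)oxy]benzene F5. Palladium-catalysed α-arylation of the lithium enolate of methyl 2-methylpropanoate (LiNCy2, Pd(dba)2, P(t-Bu)3, PhMe, rt) would give methyl 2-{2,4-bis[(triisopropylsilyl)oxy]phenyl}-2-methylpropanoate F6. NBS in MeCN would brominate the only open activated position to give methyl 2-{5-bromo-2,4-bis[(triisopropylsilyl)oxy]phenyl}-2-methylpropanoate F7. Reduction with i-Bu2AlH would give 2-{5-bromo-2,4-bis[(triisopropylsilyl)oxy]phenyl}-2-methylpropan-1-ol F8, Dess–Martin oxidation 2-{5-bromo-2,4-bis[(triisopropylsilyl)oxy]phenyl}-2-methylpropanal F9, and Wittig methylenation (Ph3P=CH2) 26.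

**Step 5.** Alkylation may occur at the B-5 oxygen or at both oxygens, and the copper salt may promote oxidation of the catechol. The fallback sets out from 8 and returns at 11, reversing the order of the two O-functionalisations. The dianion of 8 (NaH, 2.1 equiv, THF/DMF, 0 °C) would be silylated with one equivalent of TIPSCl at the more nucleophilic B-5 oxide, leaving the ester-stabilised B-4 phenoxide; silyl migration between the neighbouring oxygens can only reinforce this outcome. This gives methyl 4-hydroxy-2-(3-methylbut-2-en-1-yl)-5-[(triisopropylsilyl)oxy]benzoate F10, whose copper-catalysed propargylation with 9 (K2CO3, KI, CuI, acetone) leads directly to 11.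

**Step 9 (and 10).** Ionisation of the para-alkoxybenzylic mesylate or chloride may be followed by five-membered ring closure onto the B-2 prenyl alkene, or by hydrolysis on handling. The fallback sets out from 16 and returns at 20 without a benzylic halide. MnO2 oxidation would give 2,2-dimethyl-5-(3-methylbut-2-en-1-yl)-8-[(triisopropylsilyl)oxy]-2H-chromene-6-carbaldehyde F11. Vinylmagnesium bromide would give racemic 1-{2,2-dimethyl-5-(3-methylbut-2-en-1-yl)-8-[(triisopropylsilyl)oxy]-2H-chromen-6-yl}prop-2-en-1-ol F12, and methyl chloroformate/pyridine its methyl carbonate F13. Palladium-catalysed formate hydrogenolysis (Pd(OAc)2, PBu3, HCO2H, Et3N), which delivers hydride to the more substituted end of the allyl complex, would give 20.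

**Step 2.** Base may isomerise the skipped enynoate to the allenoate or dienoate, and some coupling may occur through the tertiary end of the prenyl unit. The fallback sets out from 4 and returns at 5, installing the ester last and at low temperature. The bromomagnesium acetylide of ethynyltrimethylsilane (EtMgBr, CuBr·SMe2 cat., THF) would be alkylated with 4 to give trimethyl(5-methylhex-4-en-1-yn-1-yl)silane F14. K2CO3/MeOH would give 5-methylhex-4-en-1-yne F15, and n-BuLi at −78 °C followed by methyl chloroformate would give 5.

## Further compounds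

F1 | step 3 | methyl 3-bromoprop-2-ynoate | COC(=O)C#CBr
F2 | step 3 | methyl 2-bromo-4,5-bis(trimethylsilyloxy)cyclohexa-1,4-diene-1-carboxylate | COC(=O)C1=C(Br)CC(O[Si](C)(C)C)=C(O[Si](C)(C)C)C1
F3 | step 3 | methyl 2-bromo-4,5-bis(trimethylsilyloxy)benzoate | COC(=O)c1cc(O[Si](C)(C)C)c(O[Si](C)(C)C)cc1Br
F4 | step 3 | methyl 2-bromo-4,5-dihydroxybenzoate | COC(=O)c1cc(O)c(O)cc1Br
F5 | step 13 | 1-bromo-2,4-bis[(triisopropylsilyl)oxy]benzene | Brc1ccc(O[Si](C(C)C)(C(C)C)C(C)C)cc1O[Si](C(C)C)(C(C)C)C(C)C
F6 | step 13 | methyl 2-{2,4-bis[(triisopropylsilyl)oxy]phenyl}-2-methylpropanoate | COC(=O)C(C)(C)c1ccc(O[Si](C(C)C)(C(C)C)C(C)C)cc1O[Si](C(C)C)(C(C)C)C(C)C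
F7 | step 13 | methyl 2-{5-bromo-2,4-bis[(triisopropylsilyl)oxy]phenyl}-2-methylpropanoate | COC(=O)C(C)(C)c1cc(Br)c(O[Si](C(C)C)(C(C)C)C(C)C)cc1O[Si](C(C)C)(C(C)C)C(C)C
F8 | step 13 | 2-{5-bromo-2,4-bis[(triisopropylsilyl)oxy]phenyl}-2-methylpropan-1-ol | OCC(C)(C)c1cc(Br)c(O[Si](C(C)C)(C(C)C)C(C)C)cc1O[Si](C(C)C)(C(C)C)C(C)C
F9 | step 13 | 2-{5-bromo-2,4-bis[(triisopropylsilyl)oxy]phenyl}-2-methylpropanal | O=CC(C)(C)c1cc(Br)c(O[Si](C(C)C)(C(C)C)C(C)C)cc1O[Si](C(C)C)(C(C)C)C(C)C
F10 | step 5 | methyl 4-hydroxy-2-(3-methylbut-2-en-1-yl)-5-[(triisopropylsilyl)oxy]benzoate | COC(=O)c1cc(O[Si](C(C)C)(C(C)C)C(C)C)c(O)cc1CC=C(C)C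
F11 | step 9 | 2,2-dimethyl-5-(3-methylbut-2-en-1-yl)-8-[(triisopropylsilyl)oxy]-2H-chromene-6-carbaldehyde | O=Cc1cc(O[Si](C(C)C)(C(C)C)C(C)C)c2OC(C)(C)C=Cc2c1CC=C(C)C
F12 | step 9 | 1-{2,2-dimethyl-5-(3-methylbut-2-en-1-yl)-8-[(triisopropylsilyl)oxy]-2H-chromen-6-yl}prop-2-en-1-ol (racemic) | C=CC(O)c1cc(O[Si](C(C)C)(C(C)C)C(C)C)c2OC(C)(C)C=Cc2c1CC=C(C)C
F13 | step 9 | 1-{2,2-dimethyl-5-(3-methylbut-2-en-1-yl)-8-[(triisopropylsilyl)oxy]-2H-chromen-6-yl}prop-2-en-1-yl methyl carbonate (racemic) | C=CC(OC(=O)OC)c1cc(O[Si](C(C)C)(C(C)C)C(C)C)c2OC(C)(C)C=Cc2c1CC=C(C)C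
F14 | step 2 | trimethyl(5-methylhex-4-en-1-yn-1-yl)silane | CC(C)=CCC#C[Si](C)(C)C
F15 | step 2 | 5-methylhex-4-en-1-yne | CC(C)=CCC#C
A1 | alternative 1 | bis(methoxymethyl) ether of Kazinol K | C=CC(C)(C)c1cc(CCCc2cc(OCOC)c3OC(C)(C)C=Cc3c2CC=C(C)C)c(OCOC)cc1O
A2 | alternative 1 | A-5 acetyl, A-4 tert-butyl carbonate precursor with methoxymethyl ethers at A-2 and B-5 | CC(=O)c1cc(CCCc2cc(OCOC)c3OC(C)(C)C=Cc3c2CC=C(C)C)c(OCOC)cc1OC(=O)OC(C)(C)C
A3 | alternative 1 | methyllithium | [Li]C
A4 | alternative 1 | dimethyl ortho-quinone methide of ring A | CC(C)=C1C=C(CCCc2cc(OCOC)c3OC(C)(C)C=Cc3c2CC=C(C)C)C(OCOC)=CC1=O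
A5 | alternative 1 | vinylmagnesium bromide | C=C[Mg]Br
A6 | alternative 2 | 8-hydroxy-6-[(methoxymethoxy)methyl]-2,2-dimethyl-5-(3-methylbut-2-en-1-yl)-2H-chromene | COCOCc1cc(O)c2OC(C)(C)C=Cc2c1CC=C(C)C
A7 | alternative 2 | (Z)-4-{6-fluoro-3-[(methoxymethoxy)methyl]-2-(3-methylbut-2-en-1-yl)phenyl}-2-methylbut-3-en-2-ol | COCOCc1ccc(F)c(/C=C\C(C)(C)O)c1CC=C(C)C
A8 | alternative 2 | B-4/B-5 aryne as its lithium alkoxide | COCOCC1=CC#CC(/C=C\C(C)(C)O[Li])=C1CC=C(C)C
A9 | alternative 3 | 6-[(methoxymethoxy)methyl]-2,2-dimethyl-4,5-bis(3-methylbut-2-en-1-yl)-1,3-benzodioxole | COCOCc1cc2OC(C)(C)Oc2c(CC=C(C)C)c1CC=C(C)C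
A10 | alternative 3 | 6-[(methoxymethoxy)methyl]-2,2-dimethyl-5-(trimethylsilyl)-1,3-benzodioxol-4-yl trifluoromethanesulfonate | COCOCc1cc2OC(C)(C)Oc2c(OS(=O)(=O)C(F)(F)F)c1[Si](C)(C)C
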